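**Conventions.** Bn = benzyl, TBS = tert-butyldimethylsilyl, TMS = trimethylsilyl. Ar = 3,4-bis(benzyloxy)phenyl. Gall = 3,4,5-tris(benzyloxy)benzoyl. "Protected U-4β-yl" = the 5,7,3′,4′-tetra-O-benzyl-3-O-Gall-(−)-epicatechin residue bonded through C4, trans to its C3 oxygen. Flavan numbering is used for units U, M and L.

**Assumption.** Compounds 1, 6, 10, 13, 15 and 24 are taken as purchasable; the ketene acetal geometry of 18 and the carbinol configuration of 23 are drawn for the isomer expected to predominate and have no bearing on later steps.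

## Analysis of the target

The target is a B-type proanthocyanidin trimer built from three chroman units. Unit U, (−)-epicatechin 3-O-gallate, is bonded from its C4 to C6 of unit M, a second epicatechin 3-O-gallate, and C4 of unit M is bonded to C8 of unit L, (+)-catechin. There are eight stereocentres. In units U and M the C2 aryl group and the C3 oxygen are cis (2R,3R) and the C4 aryl bond is trans to the C3 oxygen (4β); unit L is 2,3-trans (2R,3S). Eighteen phenols, two aryl esters and two doubly benzylic interflavan bonds make the free compound sensitive to air, base and acid, so all hydroxyls are carried as benzyl ethers and released only in the last step. The hard points are the 4→6 bond, because a flavan C4 cation normally attacks C8 of its partner, and the need to place the two identical gallates on chosen oxygens. The strategy rests on ring A of unit M: C6 sits between the oxygen-bearing C5 and C7 exactly as the central carbon of a 1,3-dicarbonyl compound sits between its two carbonyls. Ring C of unit M, with its cis C2 aryl and C3 oxygen, is a dihydropyranone fused through C4a and C8a. Ring A can therefore be grown from an acetoacetate that already carries unit U on its central carbon, which fixes the 4→6 bond before the ring exists.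

## Retrosynthetic reasoning

**30 from 29.** The nineteen O-benzyl bonds are cut last. One hydrogenolysis releases every phenol and the C3 alcohol of unit L without touching the esters or the interflavan bonds.

**29 from 28 and 13.** The ester C–O bond at C3 of unit M is cut. Placing this gallate after the trimer is assembled keeps an α-acyloxy ketone out of the route; the forward step only has to acylate one free secondary alcohol.

**28 from 27.** The Si–O bond at C3 of unit M is cut. The silyl ether is the only group that distinguishes this oxygen from the benzylated C3 oxygen of unit L.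

**27 from 23 and 26.** The C4(M)–C8(L) bond is cut. This is the one interflavan bond for which Friedel–Crafts coupling has the natural regiochemistry. The forward reaction must ionise the C4 carbinol of 23 and deliver C8 of 26 to the face opposite the C2 aryl and C3 silyloxy groups.

**23 from 22 from 21.** The C4–H bond (hydride reduction) and the two phenol O-benzyl bonds are cut. The ketone of 21 is the latent leaving group for the bond to unit L. Benzylation has to be done without base because C3 is adjacent to the ketone.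

**21 from 18 and 9.** C8–C8a and C4a–C5 of ring A of unit M are cut. This is the only disconnection that gives a unit-U fragment in which the future C6 is a nucleophilic 1,3-dicarbonyl carbon, and a unit-M fragment in which C2 and C3 are already cis. The forward reaction must add the diene terminus to C8a, close the ring on the bromine-bearing C4a and aromatise without disturbing C2 and C3.

**9 from 8, and 8 from 5 and 6.** The C–Br bond is cut, then O1–C6 and C2–C3 of the pyranone (hetero-Diels–Alder). The cycloaddition must set both stereocentres, cis from the (Z)-silyloxy terminus of 5 and absolute from a chiral catalyst.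

**5 from 4 from 3 from 1.** Two Si–O bonds and one C–O bond are cut. The diene must carry its extra oxygen on the terminal carbon that becomes C3 of the pyranone, not on an inner carbon, and α′-oxidation of 1 supplies it.

**18 from 16, and 16 from 14 and 15.** Two Si–O bonds are cut, then the C4(U)–C bond. The benzylic cation from 14 is taken by the central carbon of 15, which makes the 4→6 bond in disguise; the C3 ester guides the nucleophile to the β-face.

**14 from 12 and 13, 12 from 11, 11 from 10; 26 from 25 from 24.** Ester, C4–O and O-benzyl bonds are cut. All stereocentres of units U and L come from the natural flavan-3-ols.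

## Alternatives that were turned down

**Alternative 1:** Anodic ortho-quinone methide cycloaddition to form ring C of unit M.
- **Disconnection:** C3–C4 and O1–C2 of ring C of unit M, with unit L already on the benzylic carbon and a methyl ester holding the place of unit U at C6.
- **Forward key step:** two-electron oxidation of phenol A1 at a carbon anode (LiClO4, 2,6-lutidine) gives an ortho-quinone methide, which adds the (Z)-enol ester A2 in an inverse-demand hetero-Diels–Alder reaction to give A3.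
- **For:** it is stronger than the chosen route in bond economy around unit M. Ring C, the gallate and the bond to unit L arrive in one step, and no late esterification or Lewis-acid coupling is needed.
- **Against:** three stereocentres are created on a planar quinone methide whose only chiral influence is the remote unit L, so facial control is weak. Nineteen electron-rich benzyl ethers compete for the anode. After A3 the whole of unit U must still be built from an ester on the most hindered ring carbon.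
- **Comparison:** the chosen strategy takes unit U intact from (−)-epicatechin and sets C2 and C3 of unit M with a catalyst, at the price of a less convergent end game.

**Alternative 2:** Aminocatalytic Friedel–Crafts alkylation to set C4 and close a lactol.
- **Disconnection:** C4–C4a and O1–C2 of ring C of unit M.
- **Forward key step:** α,α-diphenylprolinol trimethylsilyl ether converts enal A5 into its iminium ion; the free ortho carbon of phenol A4 adds to the β-carbon and the phenol oxygen closes the lactol A6.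
- **For:** it is stronger in convergence and in the way C4 of unit M is controlled. Both interflavan bonds are in place and the configuration at C4 is set by the catalyst rather than by neighbouring groups. The reaction type is well established for electron-rich phenols.
- **Against:** A6 has neither the C2 aryl group nor the C3 oxygen. Introducing both cis to each other and trans to the C4 substituent on a crowded lactol would cost several steps with no obvious stereocontrol. The β-carbon of A5 is also flanked by a doubly ortho-substituted aryl ring, which slows the addition.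
- **Comparison:** the chosen strategy has the cis C2/C3 pair before ring A is formed and gets C4 from the reliable 3,4-trans coupling.

**Alternative 3:** Three-component quinone methide cycloaddition to assemble unit U.
- **Disconnection:** C4–C4a, C3–C4 and O1–C2 of ring C of unit U.
- **Forward key step:** 3,3′-bis(2,4,6-triisopropylphenyl)-1,1′-binaphthyl-2,2′-diyl hydrogen phosphate condenses phenol A7 with aldehyde A8 to an ortho-quinone methide, which adds enol ester A2 to give A9.
- **For:** it is stronger in atom and step economy for unit U. Three achiral pieces give the gallated flavan with the future ring A of unit M attached, and no natural product is needed.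
- **Against:** it rebuilds the one unit that (−)-epicatechin supplies in three steps. The enol ester is a weak partner for the quinone methide, and the doubly ortho-substituted aldehyde condenses slowly. After A9, ring C of unit M, all its stereocentres and the bond to unit L are still missing.
- **Comparison:** the chosen strategy spends its key step on the junction between units U and M, which is the part no natural building block provides.

Key step: step 11

## Route

Step 1
Reactants: 1 (E)-1-methoxy-3-(trimethylsilyloxy)buta-1,3-diene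
Product: 3 (E)-1-hydroxy-4-methoxybut-3-en-2-one, via α-silyloxy enone 2 (not isolated)
Conditions: mCPBA, NaHCO3, CH2Cl2, −20 °C; then MeOH, cat. citric acid, 0 °C
Reagents that add atoms: meta-chloroperoxybenzoic acid, O=C(OO)c1cccc(Cl)c1
Why: Rubottom oxidation; the peracid epoxidises the more electron-rich silyl enol ether double bond, silyl migration gives the α-silyloxy ketone and methanolysis frees the alcohol.

Step 2
Reactants: 3 (E)-1-hydroxy-4-methoxybut-3-en-2-one
Product: 4 (E)-1-(tert-butyldimethylsilyloxy)-4-methoxybut-3-en-2-one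
Conditions: TBSCl, imidazole, CH2Cl2, 0 °C → rt
Reagents that add atoms: tert-butyldimethylsilyl chloride, CC(C)(C)[Si](C)(C)Cl
Why: Standard silylation of a primary alcohol; the vinylogous ester is inert to imidazole.

Step 3
Reactants: 4 (E)-1-(tert-butyldimethylsilyloxy)-4-methoxybut-3-en-2-one
Product: 5 (1E,3Z)-4-(tert-butyldimethylsilyloxy)-1-methoxy-3-(trimethylsilyloxy)buta-1,3-diene
Conditions: TMSOTf, Et3N, Et2O, 0 °C
Reagents that add atoms: trimethylsilyl trifluoromethanesulfonate, C[Si](C)(C)OS(=O)(=O)C(F)(F)F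
Why: Soft enolisation towards the only enolisable α-carbon; α-oxygenated ketones give mainly the (Z)-enol ether with the two oxygens cis, which is the geometry needed for a cis pyranone.

Step 4
Reactants: 5 (1E,3Z)-4-(tert-butyldimethylsilyloxy)-1-methoxy-3-(trimethylsilyloxy)buta-1,3-diene; 6 3,4-bis(benzyloxy)benzaldehyde
Product: 8 (2R,3S)-2-Ar-3-(tert-butyldimethylsilyloxy)-2,3-dihydro-4H-pyran-4-one (2,3-cis), via 6-methoxy-4-silyloxy dihydropyran cycloadduct 7 (not isolated)
Conditions: Zr(OtBu)4 (10 mol %), 3,3′-diiodo-1,1′-bi-2-naphthol (enantiomer that gives 2R), n-PrOH, H2O (trace), toluene, −20 °C; then CF3CO2H, CH2Cl2, 0 °C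
Reagents that add atoms: none
Why: Catalytic asymmetric hetero-Diels–Alder reaction of a 4-oxygenated Danishefsky-type diene; the (Z)-silyloxy terminus places the C3 oxygen cis to the aryl group, the chiral zirconium binaphtholate selects the aldehyde face (C2 R, hence C3 S), and acid expels methoxytrimethylsilane to unveil the enone.

Step 5
Reactants: 8 (2R,3S)-2-Ar-3-(tert-butyldimethylsilyloxy)-2,3-dihydro-4H-pyran-4-one
Product: 9 (2R,3S)-5-bromo-2-Ar-3-(tert-butyldimethylsilyloxy)-2,3-dihydro-4H-pyran-4-one (2,3-cis)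
Conditions: NBS, CH2Cl2, 0 °C, dark
Reagents that add atoms: N-bromosuccinimide, O=C1CCC(=O)N1Br
Why: Electrophilic α-bromination of a vinylogous ester; the enol ether β-carbon C5 is the most nucleophilic site and succinimide anion removes the proton, so no base reaches the C3 centre.

Step 6
Reactants: 10 (−)-epicatechin
Product: 11 5,7,3′,4′-tetra-O-benzyl-(−)-epicatechin (2R,3R)
Conditions: BnBr, K2CO3, DMF, 0 °C → rt
Reagents that add atoms: benzyl bromide, BrCc1ccccc1
Why: Williamson etherification of the four phenols; the secondary alcohol is not deprotonated by carbonate.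

Step 7
Reactants: 11 5,7,3′,4′-tetra-O-benzyl-(−)-epicatechin
Product: 12 5,7,3′,4′-tetra-O-benzyl-4β-(2-ethoxyethoxy)-(−)-epicatechin (C2 and C3 as in epicatechin, 3,4-trans)
Conditions: DDQ, 2-ethoxyethanol, CH2Cl2, rt
Reagents that add atoms: 2-ethoxyethanol, CCOCCO
Why: Benzylic oxidation by hydride abstraction at C4 to the cation stabilised by the 5- and 7-alkoxy groups; the alcohol adds from the β-face, anti to the C2 aryl and C3 hydroxyl groups, which sets C4.

Step 8
Reactants: 12 5,7,3′,4′-tetra-O-benzyl-4β-(2-ethoxyethoxy)-(−)-epicatechin; 13 3,4,5-tris(benzyloxy)benzoic acid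
Product: 14 5,7,3′,4′-tetra-O-benzyl-4β-(2-ethoxyethoxy)-3-O-Gall-(−)-epicatechin
Conditions: DCC, DMAP (cat.), CH2Cl2, rt
Reagents that add atoms: none
Why: Steglich esterification of the C3 alcohol; the basic medium leaves the acid-labile C4 ether untouched.

Step 9
Reactants: 14 5,7,3′,4′-tetra-O-benzyl-4β-(2-ethoxyethoxy)-3-O-Gall-(−)-epicatechin; 15 methyl 3-(trimethylsilyloxy)but-2-enoate
Product: 16 methyl 2-(protected U-4β-yl)-3-oxobutanoate (both epimers at the α-carbon)
Conditions: 15 (3 equiv), TMSOTf (0.3 equiv), CH2Cl2, −78 → −40 °C; pyridine quench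
Reagents that add atoms: none
Why: Mukaiyama-type alkylation of a benzylic cation; the C4 ether is ionised, the C3 ester carbonyl bridges the cation on the α-face, and the silyl enol ether attacks through its central carbon from the β-face, so C4 is set trans to the C3 oxygen by the neighbouring centre.

Step 10
Reactants: 16 methyl 2-(protected U-4β-yl)-3-oxobutanoate
Product: 18 1-methoxy-2-(protected U-4β-yl)-1,3-bis(trimethylsilyloxy)buta-1,3-diene, via mono-silyl enol ether 17 (not isolated)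
Conditions: TMSOTf, Et3N, Et2O, 0 °C; filter and concentrate under argon; then LiN(iPr)2, THF, −78 °C; TMSCl, −78 → 0 °C; used crude
Reagents that add atoms: trimethylsilyl trifluoromethanesulfonate, C[Si](C)(C)OS(=O)(=O)C(F)(F)F; chlorotrimethylsilane, C[Si](C)(C)Cl
Why: Two-stage preparation of a 2-substituted 1,3-bis(silyloxy)diene; soft enolisation gives the conjugated silyl enol ether, then γ-deprotonation of its methyl group and O-silylation give the ketene acetal, the hindered ester and benzyl ethers being inert to the amide base at −78 °C.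

Step 11
Reactants: 18 1-methoxy-2-(protected U-4β-yl)-1,3-bis(trimethylsilyloxy)buta-1,3-diene; 9 (2R,3S)-5-bromo-2-Ar-3-(tert-butyldimethylsilyloxy)-2,3-dihydro-4H-pyran-4-one
Product: 21 (2R,3S)-2-Ar-3-(tert-butyldimethylsilyloxy)-5,7-dihydroxy-6-(protected U-4β-yl)chroman-4-one (2,3-cis), via cis-fused bromo cycloadduct 19 (not isolated), via bis(trimethylsilyl) aryl ether 20 (not isolated)
Conditions: 9 (1.5 equiv), 2,4,6-collidine (2 equiv), toluene, 80 → 110 °C, sealed vessel, argon; then citric acid, MeOH–THF, 0 °C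
Reagents that add atoms: none
Why: Proposed new method: the terminal CH2 of 18, the diene carbon with the largest HOMO coefficient, should add to C8a (C6 of 9), the β-carbon of the α-bromo vinylogous ester, and the α-bromo enolate so formed should close on the ketene acetal carbon, an asynchronous [4+2] addition that makes C8–C8a and then C4a–C5 and closes the six-membered carbocycle as cycloadduct 19. 1,4-Loss of methanol from the C5 silyl ketal (C8–H and C5–OMe across C6=C7) turns ring A into a 1,2-dihydroarene, and loss of HBr across C4a–C8a, driven by aromatisation, gives the bis-silyl ether 20; collidine is a weak, hindered base that takes up HBr. The closest known reaction type is the regiospecific Diels–Alder addition and aromatisation of 1,1,3-trioxygenated butadienes with 2-haloquinones and other α-halo enones; it has not been shown for an α-bromo dihydropyranone or for a diene with so large a central substituent. No stereocentre is created, since the ring-fusion centres of 19 disappear on aromatisation. C2 and C3 of unit M are spectators and should stay cis because neither a strong base nor a protic acid is present while the ketone is exposed. Regioselectivity follows from the match of the nucleophilic CH2 terminus with the enone β-carbon, reinforced by bromine on the α-carbon, and it places unit U on the carbon between the two new oxygens. The ring oxygen should be retained because C4a carries bromine and no hydrogen, so no enolate can form next to C8a before ring A is aromatic. Mild acidic methanolysis then cleaves only the two aryl trimethylsilyl ethers.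

Step 12
Reactants: 21 (2R,3S)-2-Ar-3-(tert-butyldimethylsilyloxy)-5,7-dihydroxy-6-(protected U-4β-yl)chroman-4-one
Product: 22 (2R,3S)-2-Ar-5,7-bis(benzyloxy)-3-(tert-butyldimethylsilyloxy)-6-(protected U-4β-yl)chroman-4-one
Conditions: BnOH (4 equiv), PPh3, DIAD, toluene, 0 → 40 °C
Reagents that add atoms: benzyl alcohol, OCc1ccccc1
Why: Mitsunobu etherification of phenols; it runs at neutral pH, so the C3 centre next to the ketone is not enolised and ring C is not opened, which carbonate and benzyl bromide would risk.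

Step 13
Reactants: 22 (2R,3S)-2-Ar-5,7-bis(benzyloxy)-3-(tert-butyldimethylsilyloxy)-6-(protected U-4β-yl)chroman-4-one
Product: 23 2-Ar-5,7-bis(benzyloxy)-3-(tert-butyldimethylsilyloxy)-6-(protected U-4β-yl)chroman-4-ol (2,3-cis, 3,4-cis expected)
Conditions: NaBH4, CeCl3·7H2O, THF–MeOH, −20 → 0 °C
Reagents that add atoms: none
Why: Luche reduction of the aryl ketone under weakly basic conditions; hydride should approach anti to the pseudoaxial C3 silyloxy group, and the configuration of the new carbinol is erased in step 16.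

Step 14
Reactants: 24 (+)-catechin
Product: 25 5,7,3′,4′-tetra-O-benzyl-(+)-catechin (2R,3S)
Conditions: BnBr, K2CO3, DMF, 0 °C → rt
Reagents that add atoms: benzyl bromide, BrCc1ccccc1
Why: Williamson etherification of the four phenols, as in step 6.

Step 15
Reactants: 25 5,7,3′,4′-tetra-O-benzyl-(+)-catechin
Product: 26 3,5,7,3′,4′-penta-O-benzyl-(+)-catechin (2R,3S)
Conditions: NaH, BnBr, DMF, 0 °C → rt
Reagents that add atoms: benzyl bromide, BrCc1ccccc1
Why: Williamson etherification of the secondary alkoxide; with the phenols capped no quinone methide can form, so C2 is safe, and the C3 oxygen of unit L is kept distinct from that of unit M.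

Step 16
Reactants: 23 2-Ar-5,7-bis(benzyloxy)-3-(tert-butyldimethylsilyloxy)-6-(protected U-4β-yl)chroman-4-ol; 26 3,5,7,3′,4′-penta-O-benzyl-(+)-catechin
Product: 27 protected trimer: unit M (5,7,3′,4′-tetra-O-benzyl, 3-O-TBS, epicatechin configuration) bearing protected U-4β-yl at C6 and bonded from C4 (4β) to C8 of 26
Conditions: 26 (4 equiv), TMSOTf (0.5 equiv), 4 Å molecular sieves, CH2Cl2, −78 → −40 °C; Et3N quench
Reagents that add atoms: none
Why: Friedel–Crafts alkylation by the C4 benzylic cation stabilised by the 5- and 7-benzyloxy groups; C8 is the more nucleophilic ring carbon of benzylated catechin, and attack anti to the C2 aryl and C3 silyloxy groups sets C4 of unit M 3,4-trans.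

Step 17
Reactants: 27 protected trimer with 3-O-TBS on unit M
Product: 28 protected trimer with free C3 hydroxyl on unit M
Conditions: HF·pyridine, THF–pyridine, 0 °C → rt
Reagents that add atoms: none
Why: Buffered fluoride cleaves the secondary silyl ether without acyl transfer or hydrolysis of the gallate on unit U.

Step 18
Reactants: 28 protected trimer with free C3 hydroxyl on unit M; 13 3,4,5-tris(benzyloxy)benzoic acid
Product: 29 fully benzylated target: units U and M 3-O-Gall, unit L 3-O-benzyl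
Conditions: DCC, DMAP, CH2Cl2, rt → 35 °C
Reagents that add atoms: none
Why: Steglich esterification; the C3 hydroxyl of unit M is the only free hydroxyl in the molecule.

Step 19
Reactants: 29 fully benzylated target
Product: 30 CNP0112921.1
Conditions: H2 (1 atm), Pd(OH)2/C, THF–MeOH–H2O, rt; filtration and freeze-drying under argon
Reagents that add atoms: none
Why: Hydrogenolysis of nineteen benzyl ethers; the aryl esters, the interflavan bonds and all stereocentres are stable under neutral hydrogenation.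

## Compound list

1 | (E)-1-methoxy-3-(trimethylsilyloxy)buta-1,3-diene | CO/C=C/C(=C)O[Si](C)(C)C | starting material
2 | (E)-4-methoxy-1-(trimethylsilyloxy)but-3-en-2-one | CO/C=C/C(=O)CO[Si](C)(C)C | intermediate
3 | (E)-1-hydroxy-4-methoxybut-3-en-2-one | CO/C=C/C(=O)CO | intermediate
4 | (E)-1-(tert-butyldimethylsilyloxy)-4-methoxybut-3-en-2-one | CO/C=C/C(=O)CO[Si](C)(C)C(C)(C)C | intermediate
5 | (1E,3Z)-4-(tert-butyldimethylsilyloxy)-1-methoxy-3-(trimethylsilyloxy)buta-1,3-diene | CO/C=C/C(=C/O[Si](C)(C)C(C)(C)C)O[Si](C)(C)C | intermediate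
6 | 3,4-bis(benzyloxy)benzaldehyde | O=Cc1ccc(OCc2ccccc2)c(OCc2ccccc2)c1 | starting material
7 | (2R,3S)-2-Ar-3-(tert-butyldimethylsilyloxy)-6-methoxy-4-(trimethylsilyloxy)-3,6-dihydro-2H-pyran (C6 either configuration) | COC1C=C(O[Si](C)(C)C)[C@@H](O[Si](C)(C)C(C)(C)C)[C@@H](c2ccc(OCc9ccccc9)c(OCc9ccccc9)c2)O1 | intermediate
8 | (2R,3S)-2-Ar-3-(tert-butyldimethylsilyloxy)-2,3-dihydro-4H-pyran-4-one, cis | C1=CO[C@H](c2ccc(OCc9ccccc9)c(OCc9ccccc9)c2)[C@H](O[Si](C)(C)C(C)(C)C)C1=O | intermediate
9 | (2R,3S)-5-bromo-2-Ar-3-(tert-butyldimethylsilyloxy)-2,3-dihydro-4H-pyran-4-one, cis | BrC1=CO[C@H](c2ccc(OCc9ccccc9)c(OCc9ccccc9)c2)[C@H](O[Si](C)(C)C(C)(C)C)C1=O | intermediate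
10 | (−)-epicatechin, (2R,3R) | O[C@@H]1Cc2c(O)cc(O)cc2O[C@@H]1c1ccc(O)c(O)c1 | starting material
11 | 5,7,3′,4′-tetra-O-benzyl-(−)-epicatechin | O[C@@H]1Cc2c(OCc9ccccc9)cc(OCc9ccccc9)cc2O[C@@H]1c1ccc(OCc9ccccc9)c(OCc9ccccc9)c1 | intermediate
12 | 5,7,3′,4′-tetra-O-benzyl-4β-(2-ethoxyethoxy)-(−)-epicatechin, 2,3-cis-3,4-trans | O[C@@H]1[C@@H](OCCOCC)c2c(OCc9ccccc9)cc(OCc9ccccc9)cc2O[C@@H]1c1ccc(OCc9ccccc9)c(OCc9ccccc9)c1 | intermediate
13 | 3,4,5-tris(benzyloxy)benzoic acid | O=C(O)c1cc(OCc2ccccc2)c(OCc2ccccc2)c(OCc2ccccc2)c1 | starting material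
14 | 5,7,3′,4′-tetra-O-benzyl-4β-(2-ethoxyethoxy)-3-O-[3,4,5-tris(benzyloxy)benzoyl]-(−)-epicatechin | O=C(c5cc(OCc9ccccc9)c(OCc9ccccc9)c(OCc9ccccc9)c5)O[C@@H]1[C@@H](OCCOCC)c2c(OCc9ccccc9)cc(OCc9ccccc9)cc2O[C@@H]1c1ccc(OCc9ccccc9)c(OCc9ccccc9)c1 | intermediate
15 | methyl 3-(trimethylsilyloxy)but-2-enoate | COC(=O)C=C(C)O[Si](C)(C)C | starting material
16 | methyl 2-(protected U-4β-yl)-3-oxobutanoate, both α-epimers | O=C(c5cc(OCc9ccccc9)c(OCc9ccccc9)c(OCc9ccccc9)c5)O[C@@H]1[C@@H](C(C(C)=O)C(=O)OC)c2c(OCc9ccccc9)cc(OCc9ccccc9)cc2O[C@@H]1c1ccc(OCc9ccccc9)c(OCc9ccccc9)c1 | intermediate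
17 | methyl 2-(protected U-4β-yl)-3-(trimethylsilyloxy)but-2-enoate | O=C(c5cc(OCc9ccccc9)c(OCc9ccccc9)c(OCc9ccccc9)c5)O[C@@H]1[C@@H](C(C(=O)OC)=C(C)O[Si](C)(C)C)c2c(OCc9ccccc9)cc(OCc9ccccc9)cc2O[C@@H]1c1ccc(OCc9ccccc9)c(OCc9ccccc9)c1 | intermediate
18 | 1-methoxy-2-(protected U-4β-yl)-1,3-bis(trimethylsilyloxy)buta-1,3-diene, methoxy trans to unit U | O=C(c5cc(OCc9ccccc9)c(OCc9ccccc9)c(OCc9ccccc9)c5)O[C@@H]1[C@@H](/C(C(=C)O[Si](C)(C)C)=C(/OC)O[Si](C)(C)C)c2c(OCc9ccccc9)cc(OCc9ccccc9)cc2O[C@@H]1c1ccc(OCc9ccccc9)c(OCc9ccccc9)c1 | intermediate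
19 | cis-fused cycloadduct: (2R,3S)-2-Ar-4a-bromo-3-(tert-butyldimethylsilyloxy)-5-methoxy-6-(protected U-4β-yl)-5,7-bis(trimethylsilyloxy)-2,3,4a,5,8,8a-hexahydrochromen-4-one (C4a, C5, C8a unassigned) | O=C(c5cc(OCc9ccccc9)c(OCc9ccccc9)c(OCc9ccccc9)c5)O[C@@H]1[C@@H](C3=C(O[Si](C)(C)C)CC4O[C@H](c6ccc(OCc9ccccc9)c(OCc9ccccc9)c6)[C@H](O[Si](C)(C)C(C)(C)C)C(=O)C4(Br)C3(OC)O[Si](C)(C)C)c2c(OCc9ccccc9)cc(OCc9ccccc9)cc2O[C@@H]1c1ccc(OCc9ccccc9)c(OCc9ccccc9)c1 | intermediate
20 | (2R,3S)-2-Ar-3-(tert-butyldimethylsilyloxy)-6-(protected U-4β-yl)-5,7-bis(trimethylsilyloxy)chroman-4-one | O=C(c5cc(OCc9ccccc9)c(OCc9ccccc9)c(OCc9ccccc9)c5)O[C@@H]1[C@@H](c3c(O[Si](C)(C)C)cc4c(c3O[Si](C)(C)C)C(=O)[C@@H](O[Si](C)(C)C(C)(C)C)[C@@H](c6ccc(OCc9ccccc9)c(OCc9ccccc9)c6)O4)c2c(OCc9ccccc9)cc(OCc9ccccc9)cc2O[C@@H]1c1ccc(OCc9ccccc9)c(OCc9ccccc9)c1 | intermediate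
21 | (2R,3S)-2-Ar-3-(tert-butyldimethylsilyloxy)-5,7-dihydroxy-6-(protected U-4β-yl)chroman-4-one, 2,3-cis | O=C(c5cc(OCc9ccccc9)c(OCc9ccccc9)c(OCc9ccccc9)c5)O[C@@H]1[C@@H](c3c(O)cc4c(c3O)C(=O)[C@@H](O[Si](C)(C)C(C)(C)C)[C@@H](c6ccc(OCc9ccccc9)c(OCc9ccccc9)c6)O4)c2c(OCc9ccccc9)cc(OCc9ccccc9)cc2O[C@@H]1c1ccc(OCc9ccccc9)c(OCc9ccccc9)c1 | intermediate
22 | (2R,3S)-2-Ar-5,7-bis(benzyloxy)-3-(tert-butyldimethylsilyloxy)-6-(protected U-4β-yl)chroman-4-one | O=C(c5cc(OCc9ccccc9)c(OCc9ccccc9)c(OCc9ccccc9)c5)O[C@@H]1[C@@H](c3c(OCc9ccccc9)cc4c(c3OCc9ccccc9)C(=O)[C@@H](O[Si](C)(C)C(C)(C)C)[C@@H](c6ccc(OCc9ccccc9)c(OCc9ccccc9)c6)O4)c2c(OCc9ccccc9)cc(OCc9ccccc9)cc2O[C@@H]1c1ccc(OCc9ccccc9)c(OCc9ccccc9)c1 | intermediate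
23 | 2-Ar-5,7-bis(benzyloxy)-3-(tert-butyldimethylsilyloxy)-6-(protected U-4β-yl)chroman-4-ol, 2,3-cis-3,4-cis | O=C(c5cc(OCc9ccccc9)c(OCc9ccccc9)c(OCc9ccccc9)c5)O[C@@H]1[C@@H](c3c(OCc9ccccc9)cc4c(c3OCc9ccccc9)[C@@H](O)[C@@H](O[Si](C)(C)C(C)(C)C)[C@@H](c6ccc(OCc9ccccc9)c(OCc9ccccc9)c6)O4)c2c(OCc9ccccc9)cc(OCc9ccccc9)cc2O[C@@H]1c1ccc(OCc9ccccc9)c(OCc9ccccc9)c1 | intermediate
24 | (+)-catechin, (2R,3S) | O[C@H]1Cc2c(O)cc(O)cc2O[C@@H]1c1ccc(O)c(O)c1 | starting material
25 | 5,7,3′,4′-tetra-O-benzyl-(+)-catechin | O[C@H]1Cc2c(OCc9ccccc9)cc(OCc9ccccc9)cc2O[C@@H]1c1ccc(OCc9ccccc9)c(OCc9ccccc9)c1 | intermediate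
26 | 3,5,7,3′,4′-penta-O-benzyl-(+)-catechin | C(c9ccccc9)O[C@H]1Cc2c(OCc9ccccc9)cc(OCc9ccccc9)cc2O[C@@H]1c1ccc(OCc9ccccc9)c(OCc9ccccc9)c1 | intermediate
27 | protected trimer, unit M 3-O-TBS | O=C(c5cc(OCc9ccccc9)c(OCc9ccccc9)c(OCc9ccccc9)c5)O[C@@H]1[C@@H](c3c(OCc9ccccc9)cc4c(c3OCc9ccccc9)[C@H](c7c(OCc9ccccc9)cc(OCc9ccccc9)c8c7O[C@H](c6ccc(OCc9ccccc9)c(OCc9ccccc9)c6)[C@@H](OCc9ccccc9)C8)[C@@H](O[Si](C)(C)C(C)(C)C)[C@@H](c6ccc(OCc9ccccc9)c(OCc9ccccc9)c6)O4)c2c(OCc9ccccc9)cc(OCc9ccccc9)cc2O[C@@H]1c1ccc(OCc9ccccc9)c(OCc9ccccc9)c1 | intermediate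
28 | protected trimer, unit M 3-OH | O=C(c5cc(OCc9ccccc9)c(OCc9ccccc9)c(OCc9ccccc9)c5)O[C@@H]1[C@@H](c3c(OCc9ccccc9)cc4c(c3OCc9ccccc9)[C@H](c7c(OCc9ccccc9)cc(OCc9ccccc9)c8c7O[C@H](c6ccc(OCc9ccccc9)c(OCc9ccccc9)c6)[C@@H](OCc9ccccc9)C8)[C@@H](O)[C@@H](c6ccc(OCc9ccccc9)c(OCc9ccccc9)c6)O4)c2c(OCc9ccccc9)cc(OCc9ccccc9)cc2O[C@@H]1c1ccc(OCc9ccccc9)c(OCc9ccccc9)c1 | intermediate
29 | fully benzylated target, units U and M 3-O-[3,4,5-tris(benzyloxy)benzoyl] | O=C(c5cc(OCc9ccccc9)c(OCc9ccccc9)c(OCc9ccccc9)c5)O[C@@H]1[C@@H](c3c(OCc9ccccc9)cc4c(c3OCc9ccccc9)[C@H](c7c(OCc9ccccc9)cc(OCc9ccccc9)c8c7O[C@H](c6ccc(OCc9ccccc9)c(OCc9ccccc9)c6)[C@@H](OCc9ccccc9)C8)[C@@H](OC(=O)c5cc(OCc9ccccc9)c(OCc9ccccc9)c(OCc9ccccc9)c5)[C@@H](c6ccc(OCc9ccccc9)c(OCc9ccccc9)c6)O4)c2c(OCc9ccccc9)cc(OCc9ccccc9)cc2O[C@@H]1c1ccc(OCc9ccccc9)c(OCc9ccccc9)c1 | intermediate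
30 | CNP0112921.1 | O=C(O[C@@H]1[C@@H](c2c(O)cc3c(c2O)[C@H](c2c(O)cc(O)c4c2O[C@H](c2ccc(O)c(O)c2)[C@@H](O)C4)[C@@H](OC(=O)c2cc(O)c(O)c(O)c2)[C@@H](c2ccc(O)c(O)c2)O3)c2c(O)cc(O)cc2O[C@@H]1c1ccc(O)c(O)c1)c1cc(O)c(O)c(O)c1 | target

## Step count and risk

Total: 19 steps. Longest linear sequence: 12 steps (10 → 11 → 12 → 14 → 16 → 18 → 21 → 22 → 23 → 27 → 28 → 29 → 30; the branch from 1 is equally long).

**Step 11 (key step, proposed new method).**
- The vinylogous ester of 9 is an electron-rich, weak dienophile and the central substituent of 18 crowds the s-cis conformer, so decomposition of the diene by silyl migration or protodesilylation may outrun cycloaddition. The diene made in step 10 is equally fragile and shares this risk.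
- Aromatisation may stall. Hydrogen on C8a and bromine on C4a are cis on the ring fusion of 19, no antiperiplanar elimination is available, and C8a–H is not acidified by any carbonyl.
- Once C7 is unmasked, ring C may open by β-elimination of the ring oxygen.
- C3 may epimerise on prolonged heating.
- Fallback (known chemistry, bromine blocking of C8 and orthogonal activation of the two C4 leaving groups), from 12 and 14 back to 30: 12 is brominated at C8 with N-bromosuccinimide to the 8-bromo ether F1. Its C4 ether is exchanged with 4-methylbenzenethiol and BF3·OEt2 for the 8-bromo 4β-arylthio flavanol F2. Activation of 14 with BF3·OEt2 at −78 °C in the presence of F2, whose only free ring carbon is C6 and whose thioether is inert to the hard Lewis acid, gives the 4β→6 dimer F3. Thiophilic activation of F3 with AgBF4 in the presence of 26 gives the bromo trimer alcohol F4. Esterification with 13 gives the bromo trimer digallate F5. Hydrogenolysis over Pd(OH)2/C with Et3N removes the benzyl groups and the bromine and gives 30.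

**Step 4.**
- The electron-rich aldehyde and the silyloxy diene may give insufficient facial or cis/trans selectivity.
- Fallback, from 5 and 6 back to 8: cycloaddition with achiral Eu(fod)3 and the same acid treatment gives the racemic cis pyranone. Chromatography on a chiral stationary phase separates 8 from the (2S,3R) enantiomer F8.

**Step 12.**
- The C5 phenol is hydrogen-bonded to the ketone and flanked by unit U, so etherification may stop at the 7-O-benzyl stage.
- Fallback, from 21 back to 23: the ketone is reduced first (NaBH4, CeCl3·7H2O) to the triol F6, in which the C5 phenol is no longer chelated and no enolisable ketone remains. Benzyl bromide and K2CO3 in DMF then give 23.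

**Step 16.**
- The Lewis acid may cleave the existing 4→6 bond or let the product compete as a nucleophile, giving scrambling and oligomers. The crowded cation may also ionise slowly from a free alcohol.
- Fallback, from 23 back to 27: thiolysis of 23 with 2-mercaptobenzothiazole and BF3·OEt2 at −78 °C gives the stable 4β-(benzothiazol-2-ylthio) donor F7. F7 is activated with AgBF4 in the presence of 26 under non-acidic conditions to give 27.

## Further compounds

F1 | step 11 | 5,7,3′,4′-tetra-O-benzyl-8-bromo-4β-(2-ethoxyethoxy)-(−)-epicatechin | O[C@@H]1[C@@H](OCCOCC)c2c(OCc9ccccc9)cc(OCc9ccccc9)c(Br)c2O[C@@H]1c1ccc(OCc9ccccc9)c(OCc9ccccc9)c1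
F2 | step 11 | 5,7,3′,4′-tetra-O-benzyl-8-bromo-4β-(4-methylphenylthio)-(−)-epicatechin | O[C@@H]1[C@@H](Sc3ccc(C)cc3)c2c(OCc9ccccc9)cc(OCc9ccccc9)c(Br)c2O[C@@H]1c1ccc(OCc9ccccc9)c(OCc9ccccc9)c1
F3 | step 11 | protected U-(4β→6)-[5,7,3′,4′-tetra-O-benzyl-8-bromo-4β-(4-methylphenylthio)epicatechin] | O=C(c5cc(OCc9ccccc9)c(OCc9ccccc9)c(OCc9ccccc9)c5)O[C@@H]1[C@@H](c3c(OCc9ccccc9)c(Br)c4c(c3OCc9ccccc9)[C@H](Sc7ccc(C)cc7)[C@@H](O)[C@@H](c6ccc(OCc9ccccc9)c(OCc9ccccc9)c6)O4)c2c(OCc9ccccc9)cc(OCc9ccccc9)cc2O[C@@H]1c1ccc(OCc9ccccc9)c(OCc9ccccc9)c1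
F4 | step 11 | 8-bromo analogue of 28 (bromine on C8 of unit M, free C3 hydroxyl) | O=C(c5cc(OCc9ccccc9)c(OCc9ccccc9)c(OCc9ccccc9)c5)O[C@@H]1[C@@H](c3c(OCc9ccccc9)c(Br)c4c(c3OCc9ccccc9)[C@H](c7c(OCc9ccccc9)cc(OCc9ccccc9)c8c7O[C@H](c6ccc(OCc9ccccc9)c(OCc9ccccc9)c6)[C@@H](OCc9ccccc9)C8)[C@@H](O)[C@@H](c6ccc(OCc9ccccc9)c(OCc9ccccc9)c6)O4)c2c(OCc9ccccc9)cc(OCc9ccccc9)cc2O[C@@H]1c1ccc(OCc9ccccc9)c(OCc9ccccc9)c1
F5 | step 11 | 8-bromo analogue of 29 (bromine on C8 of unit M) | O=C(c5cc(OCc9ccccc9)c(OCc9ccccc9)c(OCc9ccccc9)c5)O[C@@H]1[C@@H](c3c(OCc9ccccc9)c(Br)c4c(c3OCc9ccccc9)[C@H](c7c(OCc9ccccc9)cc(OCc9ccccc9)c8c7O[C@H](c6ccc(OCc9ccccc9)c(OCc9ccccc9)c6)[C@@H](OCc9ccccc9)C8)[C@@H](OC(=O)c5cc(OCc9ccccc9)c(OCc9ccccc9)c(OCc9ccccc9)c5)[C@@H](c6ccc(OCc9ccccc9)c(OCc9ccccc9)c6)O4)c2c(OCc9ccccc9)cc(OCc9ccccc9)cc2O[C@@H]1c1ccc(OCc9ccccc9)c(OCc9ccccc9)c1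
F6 | step 12 | 2-Ar-3-(tert-butyldimethylsilyloxy)-6-(protected U-4β-yl)chroman-4,5,7-triol, 2,3-cis-3,4-cis | O=C(c5cc(OCc9ccccc9)c(OCc9ccccc9)c(OCc9ccccc9)c5)O[C@@H]1[C@@H](c3c(O)cc4c(c3O)[C@@H](O)[C@@H](O[Si](C)(C)C(C)(C)C)[C@@H](c6ccc(OCc9ccccc9)c(OCc9ccccc9)c6)O4)c2c(OCc9ccccc9)cc(OCc9ccccc9)cc2O[C@@H]1c1ccc(OCc9ccccc9)c(OCc9ccccc9)c1
F7 | step 16 | 2-Ar-4β-(1,3-benzothiazol-2-ylthio)-5,7-bis(benzyloxy)-3-(tert-butyldimethylsilyloxy)-6-(protected U-4β-yl)chroman, 2,3-cis-3,4-trans | O=C(c5cc(OCc9ccccc9)c(OCc9ccccc9)c(OCc9ccccc9)c5)O[C@@H]1[C@@H](c3c(OCc9ccccc9)cc4c(c3OCc9ccccc9)[C@H](Sc7nc8ccccc8s7)[C@@H](O[Si](C)(C)C(C)(C)C)[C@@H](c6ccc(OCc9ccccc9)c(OCc9ccccc9)c6)O4)c2c(OCc9ccccc9)cc(OCc9ccccc9)cc2O[C@@H]1c1ccc(OCc9ccccc9)c(OCc9ccccc9)c1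
F8 | step 4 | (2S,3R)-2-Ar-3-(tert-butyldimethylsilyloxy)-2,3-dihydro-4H-pyran-4-one, enantiomer of 8 | C1=CO[C@@H](c2ccc(OCc9ccccc9)c(OCc9ccccc9)c2)[C@@H](O[Si](C)(C)C(C)(C)C)C1=O
A1 | alternative 1 | methyl 2,6-bis(benzyloxy)-4-hydroxy-3-[(3,5,7,3′,4′-penta-O-benzyl-(+)-catechin-8-yl)methyl]benzoate | COC(=O)c3c(OCc9ccccc9)cc(O)c(c3OCc9ccccc9)Cc7c(OCc9ccccc9)cc(OCc9ccccc9)c8c7O[C@H](c6ccc(OCc9ccccc9)c(OCc9ccccc9)c6)[C@@H](OCc9ccccc9)C8
A2 | alternative 1 | (Z)-2-[3,4-bis(benzyloxy)phenyl]ethenyl 3,4,5-tris(benzyloxy)benzoate | O=C(O/C=C\c1ccc(OCc9ccccc9)c(OCc9ccccc9)c1)c1cc(OCc9ccccc9)c(OCc9ccccc9)c(OCc9ccccc9)c1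
A3 | alternative 1 | perbenzylated M(4β→8)L dimer with C3 gallate and a methyl ester at C6 of unit M | COC(=O)c3c(OCc9ccccc9)cc4c(c3OCc9ccccc9)[C@H](c7c(OCc9ccccc9)cc(OCc9ccccc9)c8c7O[C@H](c6ccc(OCc9ccccc9)c(OCc9ccccc9)c6)[C@@H](OCc9ccccc9)C8)[C@@H](OC(=O)c5cc(OCc9ccccc9)c(OCc9ccccc9)c(OCc9ccccc9)c5)[C@@H](c6ccc(OCc9ccccc9)c(OCc9ccccc9)c6)O4
A4 | alternative 2 | 3,5-bis(benzyloxy)-4-[5,7,3′,4′-tetra-O-benzyl-3-O-TBS-(−)-epicatechin-4β-yl]phenol | CC(C)(C)[Si](C)(C)O[C@@H]1[C@@H](c3c(OCc9ccccc9)cc(O)cc3OCc9ccccc9)c2c(OCc9ccccc9)cc(OCc9ccccc9)cc2O[C@@H]1c1ccc(OCc9ccccc9)c(OCc9ccccc9)c1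
A5 | alternative 2 | (E)-3-[3,5,7,3′,4′-penta-O-benzyl-(+)-catechin-8-yl]prop-2-enal | O=C/C=C/c7c(OCc9ccccc9)cc(OCc9ccccc9)c8c7O[C@H](c6ccc(OCc9ccccc9)c(OCc9ccccc9)c6)[C@@H](OCc9ccccc9)C8
A6 | alternative 2 | unit U bonded to C6 of the chroman-2-ol of unit M that carries unit L at C4 | CC(C)(C)[Si](C)(C)O[C@@H]1[C@@H](c3c(OCc9ccccc9)cc4c(c3OCc9ccccc9)[C@H](c7c(OCc9ccccc9)cc(OCc9ccccc9)c8c7O[C@H](c6ccc(OCc9ccccc9)c(OCc9ccccc9)c6)[C@@H](OCc9ccccc9)C8)C[C@H](O)O4)c2c(OCc9ccccc9)cc(OCc9ccccc9)cc2O[C@@H]1c1ccc(OCc9ccccc9)c(OCc9ccccc9)c1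
A7 | alternative 3 | 3,5-bis(benzyloxy)phenol | Oc1cc(OCc9ccccc9)cc(OCc9ccccc9)c1
A8 | alternative 3 | 2,6-bis(benzyloxy)-4-(triisopropylsilyloxy)benzaldehyde | O=Cc1c(OCc9ccccc9)cc(O[Si](C(C)C)(C(C)C)C(C)C)cc1OCc9ccccc9
A9 | alternative 3 | perbenzylated unit U gallate bearing at C4 the 2,6-bis(benzyloxy)-4-(triisopropylsilyloxy)phenyl ring | O=C(c5cc(OCc9ccccc9)c(OCc9ccccc9)c(OCc9ccccc9)c5)O[C@@H]1[C@@H](c3c(OCc9ccccc9)cc(O[Si](C(C)C)(C(C)C)C(C)C)cc3OCc9ccccc9)c2c(OCc9ccccc9)cc(OCc9ccccc9)cc2O[C@@H]1c1ccc(OCc9ccccc9)c(OCc9ccccc9)c1
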